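Starting material that loses a steady fraction of itself per minute gives its clock from two readings and a logarithm, so the runs can be read as rates.

| setting | eta | theta | alpha | ash | maple | larch | birch | oak | elm |
|---|---|---|---|---|---|---|---|---|---|
| starting material | 0.10 M | 0.10 M | 0.10 M | 0.10 M | 0.10 M | 0.10 M | 0.10 M (fed, over 4.0 min) | 0.10 M (fed, over 25 s) | 0.10 M (in portions, 3, over 4.0 min) |
| fresh partner | 0.20 M | 0.28 M | 0.44 M | 0.200 M | 0.200 M | 0.200 M (fed, over 4.0 min) | 0.200 M | 0.200 M | 0.200 M |
| coupling partner | 0.15 M | 0.15 M | 0.15 M | 0.150 M | 0.150 M | 0.150 M | 0.150 M | 0.150 M | 0.150 M |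
| temperature | 85 °C | 100 °C | 85 °C | 100 °C |  |  | 100 °C | 100 °C | 100 °C |
| remark | run made earlier | run made earlier | run made earlier | everything together at the start | everything together at the start at 80 °C, warmed to 100 °C at 4.0 min | the addition at 80 °C, then warmed to 100 °C; the feed brings no volume worth counting | all else is in the flask from the start; the feed brings no volume worth counting | all else is in the flask from the start; the feed brings no volume worth counting | first portion at the start, last at 4.0 min |
| time |  |  |  | 5.0 min | 5.0 min | 5.0 min | 5.0 min | 5.0 min | 5.0 min |

| run | time / min | target / % | side product / % | starting material / % |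
|---|---|---|---|---|
| eta | 0.833 | 7.2 | 7.7 | 64.0 |
| eta | 2.00 | 17.8 | 19.6 | 43.8 |
| eta | 4.00 | 23.3 | 31.6 | 28.7 |
| eta | 10.0 | 21.9 | 47.6 | 12.3 |
| theta | 0.833 | 13.9 | 25.9 | 47.0 |
| theta | 2.00 | 16.6 | 45.9 | 26.5 |
| theta | 4.00 | 15.6 | 59.3 | 11.8 |
| theta | 6.00 | 14.9 | 65.8 | 6.0 |
| alpha | 1.00 | 9.4 | 17.2 | 62.4 |
| alpha | 2.00 | 13.5 | 31.7 | 46.8 |
| alpha | 5.00 | 13.6 | 53.8 | 24.9 |
| alpha | 12.0 | 12.1 | 70.1 | 8.1 |

(scatter of a reading: 0.3 percentage points)

- a reading or a percentage of target counts all its forms, free or not

- the flask with the highest share of target in target plus side product ("all alike" if they lie within 1.5 percentage points) (ash / maple / larch / birch / oak / elm / all alike)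
- share of target in target plus side product at the end, ash
- share of target in target plus side product at the end, maple
- share of target in target plus side product at the end, larch
- share of target in target plus side product at the end, birch
- share of target in target plus side product at the end, oak
- share of target in target plus side product at the end, elm

1. The theta run opens with starting material going at 0.906 min⁻¹. Of that loss, 48.9% appears as side product, so the side route's part of the clock is 0.443 min⁻¹.

2. Between 4.00 min and 6.00 min, theta's clock reads 0.338 min⁻¹. This is the side-product clock, the fraction of standing starting material lost per minute once the loss is pseudo-first-order. The gain in side product, 6.5 percentage points, matches the loss of starting material, 5.8 points, within scatter.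

3. The whole clock slows by a factor 2.68, but the side part slows by 1.31, less. So the side part is the nearer to constant, though it does move, and this reckoning freezes it at 0.338 min⁻¹ as an estimate.

4. Fresh partner speeds the side route. Its opening rate is 0.172 min⁻¹ in the alpha run against 0.0924 min⁻¹ in the eta run, a factor 1.86 for 2.20 in charge.

5. Taking the other route as closed by 2.00 min, half of birch's feed arrives on the side clock alone. That clock, frozen at theta's value, leaves an estimated 25.9% standing at the end, and birch's share should fall below the 20.8% theta reads at 4.00 min.

The forecast gives larch the lead at 47%, with ash at 24.5%, maple at 40%, birch at 34%, oak at 25.5% and elm at 29%, saying “Birch gains from the feed”, and on birch this reckoning differs from it.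

The flask puts larch ahead at 69.1%, with ash at 26.1%, maple at 39.6%, birch at 6.54%, oak at 18.4% and elm at 13.9%.

    starting material + coupling partner → open intermediate (k = 0.160 L mol⁻¹ s⁻¹, Ea = 53.0 kJ mol⁻¹)
    coupling partner + fresh partner → second intermediate (k = 0.250 L mol⁻¹ s⁻¹, Ea = 66.0 kJ mol⁻¹)
    open intermediate + second intermediate ⇌ target (K = 26.0 L mol⁻¹, k = 0.390 L mol⁻¹ s⁻¹, Ea = 46.0 kJ mol⁻¹, ΔH = −9.00 kJ mol⁻¹)
    crystals ⇌ target, rate k4*(cs4 - [target]) while solid is left; crystals form when [target] > cs4 (solubility = 0.0720 M, k = 0.0800 s⁻¹)
    starting material + second intermediate → side product (k = 0.120 L mol⁻¹ s⁻¹, Ea = 62.0 kJ mol⁻¹)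
    (constants at 100 °C)

Birch ends with 72.1% side product against 5.05% target, and 20.0% starting material stands there, less than the 25.9% reckoned. In larch, 20.3% starting material stands at 5.00 min and 0.00501% at 50.0 min, a mean clock of 0.185 min⁻¹, slower than the 0.338 min⁻¹ read from theta. Over those minutes larch's side product climbs from 13.8% to 33.9%.

All runs are calculated for an exercise, noise included.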